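A reversible exchange cannot take a complex out of play for good, and in this flask step four is the one arrow with no way back.

    starting complex + incoming ligand ⇌ leaving ligand + complex with one exchanged (K1 = 1.1, k1 = 0.27 /M/h)
    complex with one exchanged + incoming ligand ⇌ leaving ligand + complex with two exchanged (K2 = 0.49, k2 = 0.81 /M/h)
    complex with two exchanged + incoming ligand ⇌ leaving ligand + complex with three exchanged (K3 = 1.9, k3 = 0.68 /M/h)
    starting complex + complex with one exchanged → side product (k4 = 0.70 /M/h)

starting complex 0.25 M (fed, over 40 min); incoming ligand 0.375 M; time 5.0 d

- conversion of starting complex at 5.0 d
- amount of complex with one exchanged at 5.0 d, in percent of the starting complex charged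
- amount of side product at 5.0 d, in percent of the starting complex charged
- amount of complex with three exchanged at 5.0 d, in percent of the starting complex charged
- amount of complex with one exchanged if the flask were left three thousand times as long, in percent of the starting complex charged

- in percentages every species weighs as the starting complex in it: one side product counts as two
- run time (flask): 5.0 d

I treat the feed as a charge at the start, because 40 min is far shorter than 5.0 d. As the zero of my scale I take the symmetric case, [leaving ligand] = [incoming ligand]. With the first exchange alone, whose forward half-life is 0.29 d, [complex with one exchanged]/[starting complex] then equals 1.1, so 47.6% of the complex stays as starting complex.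

Adding the other two exchanges gives the weights one, 1.1, 0.539 and 1.02, which sum to 3.66. The starting complex falls to 27.3% of the pool, meaning the four complexes not yet in side product.

Now I add the side reaction. Each event removes two complexes from the pool, so d[pool]/dt = −kd[pool]², where the drain constant kd is twice the side-reaction constant times the product of the two reacting shares: 0.115 /M/h. Its first half-time on the full charge is 1.45 d, and each forward half-life of the exchanges is shorter than that, so I treat the exchanges as a rapid pre-equilibrium beneath the drain.

The pool left at 5.0 d is then 22.5% of the charge. That gives a conversion of 93.9%, complex with one exchanged 6.76%, side product 77.5% and complex with three exchanged 6.29%. The last question, on the flask left far longer, I leave unreckoned.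

The forecast, with A the starting complex, B the complex with one exchanged and O the side product, says "A + B → O drains the metal" and gives 95.6%, 6.4%, 79%, 6.8% and 0.011%. The simulation gives 95.1%, 6.03%, 79.0%, 6.87% and 0.0102%.

This flask is not at rest at 5.00 d, where [leaving ligand]/[incoming ligand] reads 0.939. At 50.0 d the side product has climbed to 94.5%, the complex with three exchanged has fallen to 2.72% and the complex with one exchanged to 1.17%. The drain constant puts the side product there at 97.2%, while the ratio reads 0.638. For the neighbour flask with 0.15 M of starting complex, the same constant gives 67.4% side product at 5.00 d; that flask holds 59.7%, with the ratio reading 0.737.

The numbers of this flask were drawn at random within sensible limits, and the outcome is calculated.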